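The pyranone ring is closed onto ring A from outside: the two ortho bonds O1–C8a and C4–C4a are made together when the alkoxide of an enantiopure β-hydroxy Weinreb amide (O1–C2–C3–C4 already in place, C2 set by asymmetric transfer hydrogenation) adds to an aryne spanning C4a/C8a and the resulting aryl anion acylates itself. The step exploits the ortho ether-oxygen/acyl pattern of the chroman-4-one on the benzo ring. A bromine at C5 steers the aryne regiochemistry and is removed afterwards; the ketone stays masked as the Weinreb tetrahedral adduct until quench, so the base-labile flavanone centre C2 is never exposed to base.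

Key step: step 6

Remarks: flavanone numbering (O1, C2, C3, C4, C4a, C5–C8, C8a) is used. Geranyl = (2E)-3,7-dimethylocta-2,6-dien-1-yl. THP = tetrahydro-2H-pyran-2-yl, used racemic, so 9–17 are mixtures of epimers at the acetal carbon, which is lost in step 8. The target is (2S).

Step 1
Reactants: 1 methyl 4-hydroxybenzoate; 2 geranyl bromide
Product: 3 methyl 4-(geranyloxy)benzoate
Conditions: K2CO3, DMF, rt
Reagents that add atoms: none
Why: Williamson ether synthesis; the phenoxide displaces the primary allylic bromide by SN2, the hindered γ-carbon disfavouring SN2′.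

Step 2
Reactants: 3 methyl 4-(geranyloxy)benzoate; 4 N-methoxy-N-methylacetamide
Product: 6 3-[4-(geranyloxy)phenyl]-N-methoxy-N-methyl-3-oxopropanamide, via lithium enolate of the acetamide 5 (not isolated)
Conditions: LDA (2.2 equiv), 4 (2.2 equiv), THF, −78 °C; then 3, −78 → 0 °C; aq. NH4Cl
Reagents that add atoms: none
Why: crossed Claisen condensation; the amide enolate acylates at the ester, and the second equivalent of enolate deprotonates the β-keto amide as it forms, which should protect it from further addition.

Step 3
Reactants: 6 3-[4-(geranyloxy)phenyl]-N-methoxy-N-methyl-3-oxopropanamide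
Product: 7 (3S)-3-[4-(geranyloxy)phenyl]-3-hydroxy-N-methoxy-N-methylpropanamide
Conditions: RuCl[(S,S)-TsDPEN](p-cymene) (1 mol%), HCO2H/Et3N (5:2), DMF, 30–40 °C
Reagents that add atoms: none
Why: Noyori asymmetric transfer hydrogenation; the (S,S)-catalyst delivers hydride through its CH/π-organised outer-sphere transition state to the aryl ketone face that gives the (S)-carbinol (same sense as acetophenone to (S)-1-phenylethanol), and the alkenes and allylic ether are not reduced.

Step 4
Reactants: 8 4-(THP-oxy)phenol (deoxyarbutin)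
Product: 9 2,6-dibromo-4-(THP-oxy)phenol
Conditions: NBS (2.05 equiv), i-Pr2NH (10 mol%), CH2Cl2, 0 °C
Reagents that add atoms: N-bromosuccinimide, O=C1CCC(=O)N1Br
Why: amine-catalysed electrophilic ortho-bromination of a phenol; the free OH is the stronger director with its para position blocked, and the non-acidic medium should spare the THP acetal.

Step 5
Reactants: 9 2,6-dibromo-4-(THP-oxy)phenol
Product: 12 2-bromo-4-(THP-oxy)-6-(trimethylsilyl)phenyl trifluoromethanesulfonate, via aryl trimethylsilyl ether 10 (not isolated), via lithium ortho-silylphenoxide 11 (not isolated)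
Conditions: HMDS, THF, 70 °C, then evaporate; n-BuLi (1.05 equiv), THF, −78 °C; Tf2O, −78 °C → rt; aq. NaHCO3
Reagents that add atoms: hexamethyldisilazane, C[Si](C)(C)N[Si](C)(C)C; trifluoromethanesulfonic anhydride, O=S(=O)(OS(=O)(=O)C(F)(F)F)C(F)(F)F
Why: standard route to ortho-silylaryl triflates: O-silylation, then Br–Li exchange at one of the two equivalent bromines triggers a 1,3 O→C silyl shift (retro-Brook rearrangement) and the resulting phenoxide is triflated.

Step 6
Reactants: 7 (3S)-3-[4-(geranyloxy)phenyl]-3-hydroxy-N-methoxy-N-methylpropanamide; 12 2-bromo-4-(THP-oxy)-6-(trimethylsilyl)phenyl trifluoromethanesulfonate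
Product: 16 (2S)-5-bromo-2-[4-(geranyloxy)phenyl]-7-(THP-oxy)chroman-4-one, via sodium alkoxide 13 (not isolated), via bromoaryne 14 (not isolated), via tetrahedral hemiaminal salt 15 (not isolated)
Conditions: 7, NaH (1.0 equiv), THF, 0 °C; then 12 (1.3 equiv), CsF (3 equiv), 18-crown-6, THF, 0 °C → rt; AcOH, −20 °C, then pH 7 buffer
Reagents that add atoms: none
Why: Proposed new method: fluoride removes the silyl group of 12 and triflate leaves to give aryne 14; the alkoxide oxygen of 13 adds to the aryne carbon remote from bromine (C8a), and the aryl anion formed at C4a attacks the Weinreb carbonyl in a 6-exo-trig closure of the pyranone ring to give the tetrahedral adduct 15, which should release the ketone only on the acidic quench. The closest known reactions are the aryne annulation of methyl salicylates to xanthones (phenoxide addition, then intramolecular acyl substitution) and the ring-expanding aryne insertion into the amide bond of β-lactams to 2,3-dihydroquinolin-4-ones; an aliphatic β-alkoxide with a Weinreb amide acceptor has not been shown. No bond to C2 is made or broken, so the S configuration of 7 is carried over, and because the ketone stays masked as 15 under the basic conditions the base-induced opening to a 2′-hydroxychalcone that racemises flavanones cannot start. The selectivity the step needs is regiochemical: the C5 bromine distorts the aryne so that nucleophiles enter at the distal carbon, as with 3-halobenzynes, which places O1 meta and the acyl carbon para to the THP-protected oxygen, whereas a plain 4-alkoxybenzyne would give both orientations. The alkoxide is pre-formed so that no O–H proton can quench the aryl anion, and the 6-exo capture has to outrun loss of bromide from the ortho-bromoaryl anion.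

Step 7
Reactants: 16 (2S)-5-bromo-2-[4-(geranyloxy)phenyl]-7-(THP-oxy)chroman-4-one
Product: 17 (2S)-2-[4-(geranyloxy)phenyl]-7-(THP-oxy)chroman-4-one
Conditions: Bu3SnH (1.3 equiv), AIBN (cat.), PhMe, 80 °C; KF work-up
Reagents that add atoms: none
Why: radical-chain hydrodebromination; the aryl σ-radical should take hydrogen from the stannane faster than it can reach the remote trisubstituted alkenes, and the neutral conditions leave C2, the acetal and the allylic ether alone.

Step 8
Reactants: 17 (2S)-2-[4-(geranyloxy)phenyl]-7-(THP-oxy)chroman-4-one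
Product: 18 (2S)-7-hydroxy-2-[4-(geranyloxy)phenyl]chroman-4-one (target)
Conditions: PPTS (0.2 equiv), MeOH/THF, 40 °C
Reagents that add atoms: none
Why: acid-catalysed transacetalisation of the phenolic THP ether to methanol; the acid is too weak to ionise the geranyl aryl ether or to open the pyranone ring.

Compound list
1 | methyl 4-hydroxybenzoate | COC(=O)c1ccc(O)cc1 | starting material
2 | geranyl bromide, (2E)-1-bromo-3,7-dimethylocta-2,6-diene | CC(C)=CCC/C(C)=C/CBr | starting material
3 | methyl 4-(geranyloxy)benzoate | CC(C)=CCC/C(C)=C/COc1ccc(C(=O)OC)cc1 | intermediate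
4 | N-methoxy-N-methylacetamide | CC(=O)N(C)OC | starting material
5 | lithium enolate of N-methoxy-N-methylacetamide | [Li+].C=C([O-])N(C)OC | intermediate
6 | 3-[4-(geranyloxy)phenyl]-N-methoxy-N-methyl-3-oxopropanamide | CC(C)=CCC/C(C)=C/COc1ccc(C(=O)CC(=O)N(C)OC)cc1 | intermediate
7 | (3S)-3-[4-(geranyloxy)phenyl]-3-hydroxy-N-methoxy-N-methylpropanamide | CC(C)=CCC/C(C)=C/COc1ccc([C@@H](O)CC(=O)N(C)OC)cc1 | intermediate
8 | 4-(tetrahydro-2H-pyran-2-yloxy)phenol (deoxyarbutin, racemic) | Oc1ccc(OC2CCCCO2)cc1 | starting material
9 | 2,6-dibromo-4-(tetrahydro-2H-pyran-2-yloxy)phenol | Oc1c(Br)cc(OC2CCCCO2)cc1Br | intermediate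
10 | [2,6-dibromo-4-(tetrahydro-2H-pyran-2-yloxy)phenoxy]trimethylsilane | C[Si](C)(C)Oc1c(Br)cc(OC2CCCCO2)cc1Br | intermediate
11 | lithium 2-bromo-4-(tetrahydro-2H-pyran-2-yloxy)-6-(trimethylsilyl)phenoxide | [Li+].[O-]c1c(Br)cc(OC2CCCCO2)cc1[Si](C)(C)C | intermediate
12 | 2-bromo-4-(tetrahydro-2H-pyran-2-yloxy)-6-(trimethylsilyl)phenyl trifluoromethanesulfonate | O=S(=O)(Oc1c(Br)cc(OC2CCCCO2)cc1[Si](C)(C)C)C(F)(F)F | intermediate
13 | sodium (1S)-1-[4-(geranyloxy)phenyl]-3-[methoxy(methyl)amino]-3-oxopropan-1-olate | CC(C)=CCC/C(C)=C/COc1ccc([C@@H]([O-])CC(=O)N(C)OC)cc1.[Na+] | intermediate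
14 | 3-bromo-5-(tetrahydro-2H-pyran-2-yloxy)benzyne (1-bromo-2,3-didehydro-5-(THP-oxy)benzene) | BrC1=CC(OC2CCCCO2)=CC#C1 | intermediate
15 | sodium (2S)-5-bromo-2-[4-(geranyloxy)phenyl]-4-[methoxy(methyl)amino]-7-(THP-oxy)chroman-4-olate (mixture at C4) | CC(C)=CCC/C(C)=C/COc1ccc([C@@H]2CC([O-])(N(C)OC)c3c(Br)cc(OC4CCCCO4)cc3O2)cc1.[Na+] | intermediate
16 | (2S)-5-bromo-2-[4-(geranyloxy)phenyl]-7-(tetrahydro-2H-pyran-2-yloxy)chroman-4-one | CC(C)=CCC/C(C)=C/COc1ccc([C@@H]2CC(=O)c3c(Br)cc(OC4CCCCO4)cc3O2)cc1 | intermediate
17 | (2S)-2-[4-(geranyloxy)phenyl]-7-(tetrahydro-2H-pyran-2-yloxy)chroman-4-one | CC(C)=CCC/C(C)=C/COc1ccc([C@@H]2CC(=O)c3ccc(OC4CCCCO4)cc3O2)cc1 | intermediate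
18 | (2S)-7-hydroxy-2-[4-(geranyloxy)phenyl]chroman-4-one | CC(C)=CCC/C(C)=C/COc1ccc([C@@H]2CC(=O)c3ccc(O)cc3O2)cc1 | target

Total step count: 8. Longest linear sequence: 6 steps (1, 2, 3, 6, 7, 8); steps 4 and 5 form the second branch.

Steps most likely to fail

Step 6 (proposed new method). What may go wrong:
- loss of bromide from the ortho-bromoaryl anion before ring closure, giving a second aryne and 5-substituted by-products;
- transfer of the sulfonyl or silyl group of 12 to the alkoxide instead of aryne capture;
- quenching of the aryl anion by adventitious proton sources;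
- erosion of the regioselectivity.

Fallback (known chemistry), setting out from 2 and returning at 17: purchased 4-hydroxyphenylboronic acid is O-alkylated with 2 (K2CO3, acetone) to [4-(geranyloxy)phenyl]boronic acid F1. Purchased 7-hydroxychromone is protected with 3,4-dihydro-2H-pyran and PPTS as 7-(tetrahydro-2H-pyran-2-yloxy)-4H-chromen-4-one F2. A Pd(II)/pyridine-oxazoline-catalysed enantioselective conjugate addition of F1 to F2 (Pd(OCOCF3)2, t-Bu-PyOX antipode chosen for the 2S product, NH4PF6, H2O, ClCH2CH2Cl, 60 °C) should give 17 directly. Steps 4–7 are then not needed.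

Step 2. What may go wrong: sluggish acyl substitution at the electron-rich benzoate, so that the amide enolate self-condenses or decomposes on warming before it is acylated.

Fallback, setting out from 2 and returning at 6: purchased 4-hydroxybenzaldehyde is alkylated with 2 (K2CO3, DMF) to 4-(geranyloxy)benzaldehyde F3. Aldol addition of the lithium enolate 5 at −78 °C should give racemic 3-[4-(geranyloxy)phenyl]-3-hydroxy-N-methoxy-N-methylpropanamide F4, and Dess–Martin oxidation of the benzylic carbinol leads to 6. The more electrophilic aldehyde takes the place of the ester, at the cost of one oxidation.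

Step 5. What may go wrong: exchange of both bromines, incomplete silyl migration, or cleavage of the acetal by triflic acid formed from excess anhydride.

Fallback, setting out from 8 and returning at 12: monobromination (NBS, 1 equiv) gives 2-bromo-4-(tetrahydro-2H-pyran-2-yloxy)phenol F5. Silylation with HMDS, n-BuLi-induced retro-Brook shift and aqueous quench give 2-(trimethylsilyl)-4-(tetrahydro-2H-pyran-2-yloxy)phenol F6. A second ortho-bromination (NBS, i-Pr2NH cat.) gives 2-bromo-6-(trimethylsilyl)-4-(tetrahydro-2H-pyran-2-yloxy)phenol F7, which is triflated (Tf2O, pyridine, 0 °C) to 12. The exchange step then never faces two bromines.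

Further compounds
F1 | step 6 | [4-(geranyloxy)phenyl]boronic acid | CC(C)=CCC/C(C)=C/COc1ccc(B(O)O)cc1
F2 | step 6 | 7-(tetrahydro-2H-pyran-2-yloxy)-4H-chromen-4-one | O=C1C=COc2cc(OC3CCCCO3)ccc12
F3 | step 2 | 4-(geranyloxy)benzaldehyde | CC(C)=CCC/C(C)=C/COc1ccc(C=O)cc1
F4 | step 2 | racemic 3-[4-(geranyloxy)phenyl]-3-hydroxy-N-methoxy-N-methylpropanamide | CC(C)=CCC/C(C)=C/COc1ccc(C(O)CC(=O)N(C)OC)cc1
F5 | step 5 | 2-bromo-4-(tetrahydro-2H-pyran-2-yloxy)phenol | Oc1ccc(OC2CCCCO2)cc1Br
F6 | step 5 | 2-(trimethylsilyl)-4-(tetrahydro-2H-pyran-2-yloxy)phenol | C[Si](C)(C)c1cc(OC2CCCCO2)ccc1O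
F7 | step 5 | 2-bromo-6-(trimethylsilyl)-4-(tetrahydro-2H-pyran-2-yloxy)phenol | C[Si](C)(C)c1cc(OC2CCCCO2)cc(Br)c1O
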